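**Assumption:** lehualide A has no stereocentre, so "single enantiomer" is taken to mean the single geometric isomer 2'E,6'Z,9'E written in the SMILES (side-chain carbons primed, C1' on the pyrone).

## Retrosynthetic overview

1. The pyrone is the only ring made and is closed last, by lactonisation of an acyclic 3,5-diketo ester.
2. Key C–C bond (pyrone C5–C6): intermolecular aldol of the γ-dianion of methyl 2-methoxy-3-oxopentanoate with the C12 side-chain trienal, then oxidation.
3. Trienal ⇐ homoallylic alcohol ⇐ terminal alkyne, by Zr-catalysed carboalumination and ethylene oxide opening (sets 2'E).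
4. Skipped diene ⇐ Negishi alkenyl–allyl coupling of a Z-alkenylzinc (from but-2-yn-1-ol, sets 6'Z) with an E-allylic bromide (Wittig from phenylacetaldehyde, sets 9'E).
5. Methoxy keto ester ⇐ methyl 3-oxopentanoate by diazo transfer and Rh-catalysed O–H insertion into methanol.

## Route

Step 1
Reactants: 1 phenylacetaldehyde; 2 ethyl 2-(triphenylphosphoranylidene)propanoate
Product: 3 ethyl (2E)-2-methyl-4-phenylbut-2-enoate
Conditions: CH2Cl2, 0 °C → rt, 12 h
Reagents that add atoms: none
Why: Wittig olefination with an α-methyl stabilised ylide is strongly E-selective (typically ≥95:5) and neutral enough not to move the olefin into conjugation with the phenyl ring, so the 9'E geometry is set here.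

Step 2
Reactants: 3 ethyl (2E)-2-methyl-4-phenylbut-2-enoate
Product: 4 (2E)-2-methyl-4-phenylbut-2-en-1-ol
Conditions: i-Bu2AlH (2.5 equiv), CH2Cl2, −78 → 0 °C; aq. potassium sodium tartrate
Reagents that add atoms: none
Why: 1,2-reduction of the enoate by the aluminium hydride gives the allylic alcohol without touching the olefin geometry, and the minor Z isomer from step 1 is removed by chromatography here.

Step 3
Reactants: 4 (2E)-2-methyl-4-phenylbut-2-en-1-ol
Product: 5 [(2E)-4-bromo-3-methylbut-2-en-1-yl]benzene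
Conditions: CBr4, PPh3, CH2Cl2, 0 °C
Reagents that add atoms: tetrabromomethane, BrC(Br)(Br)Br
Why: Appel bromination displaces the oxyphosphonium of a primary allylic alcohol by SN2 under neutral conditions, so the E geometry is kept.

Step 4
Reactants: 6 but-2-yn-1-ol
Product: 8 (2Z)-3-iodobut-2-en-1-ol, via cyclic sodium alkenylaluminate 7 (not isolated)
Conditions: NaAlH2(OCH2CH2OMe)2, THF, 0 °C → rt; then I2, THF, −78 → 0 °C
Reagents that add atoms: iodine, II
Why: hydroxyl-directed trans-hydroalumination places Al on C3 cis to the CH2O group in a five-membered aluminate, and iodinolysis with retention gives only the Z-iodide, which fixes the future 6'Z geometry.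

Step 5
Reactants: 8 (2Z)-3-iodobut-2-en-1-ol
Product: 9 (2Z)-1-bromo-3-iodobut-2-ene
Conditions: CBr4, PPh3, CH2Cl2, 0 °C
Reagents that add atoms: tetrabromomethane, BrC(Br)(Br)Br
Why: Appel bromination of the primary allylic alcohol is an SN2 process that leaves the vinyl iodide and its geometry untouched.

Step 6
Reactants: 9 (2Z)-1-bromo-3-iodobut-2-ene; 10 trimethyl(prop-1-yn-1-yl)silane
Product: 12 [(5Z)-6-iodohept-5-en-1-yn-1-yl]trimethylsilane, via propargylic lithium reagent 11 (not isolated)
Conditions: 10, n-BuLi (0.95 equiv), THF, −78 → −20 °C; then 9, −78 → −20 °C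
Reagents that add atoms: none
Why: SN2 alkylation of the silyl-stabilised propargyl anion at the primary allylic bromide builds the 1,5-enyne, while the vinyl iodide survives because I/Li exchange with a stabilised propargyl anion is unfavourable and no free n-BuLi is left.

Step 7
Reactants: 12 [(5Z)-6-iodohept-5-en-1-yn-1-yl]trimethylsilane; 5 [(2E)-4-bromo-3-methylbut-2-en-1-yl]benzene
Product: 15 trimethyl[(5Z,8E)-6,8-dimethyl-10-phenyldeca-5,8-dien-1-yn-1-yl]silane, via alkenyllithium 13 (not isolated), via alkenylzinc bromide 14 (not isolated)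
Conditions: t-BuLi (2.0 equiv), Et2O, −78 °C; ZnBr2, THF, −78 → 0 °C; then 5, Pd(PPh3)4 (5 mol %), THF, 0 °C → rt
Reagents that add atoms: none
Why: in this Negishi alkenyl–allyl cross-coupling, I/Li exchange and transmetalation to zinc retain the alkenyl geometry (zinc is added at −78 °C before warming so the anion cannot cyclise onto the silylalkyne), and the π-allylpalladium from 5 couples at its unsubstituted CH2 terminus faster than it isomerises, giving the skipped 6'Z,9'E diene.

Step 8
Reactants: 15 trimethyl[(5Z,8E)-6,8-dimethyl-10-phenyldeca-5,8-dien-1-yn-1-yl]silane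
Product: 16 [(2E,5Z)-3,5-dimethyldeca-2,5-dien-9-yn-1-yl]benzene
Conditions: K2CO3 (0.3 equiv), MeOH–THF, rt
Reagents that add atoms: none
Why: base-catalysed methanolysis of the C(sp)–Si bond frees the terminal alkyne, and the 1,5-enyne has no activated skipped position that could isomerise.

Step 9
Reactants: 16 [(2E,5Z)-3,5-dimethyldeca-2,5-dien-9-yn-1-yl]benzene
Product: 19 (3E,7Z,10E)-4,8,10-trimethyl-12-phenyldodeca-3,7,10-trien-1-ol, via dimethylalkenylalane 17 (not isolated), via lithium alkenylalanate 18 (not isolated)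
Conditions: Me3Al (2 equiv), Cp2ZrCl2 (0.25 equiv), CH2Cl2, 0 °C → rt; evaporate volatiles; n-BuLi (1 equiv), THF–hexane, −78 °C; ethylene oxide (3 equiv, THF solution), −78 → 0 °C; H2O, then aq. potassium sodium tartrate
Reagents that add atoms: trimethylaluminium, C[Al](C)C; ethylene oxide, C1CO1
Why: Negishi Zr-catalysed carboalumination adds Me and Al syn across the terminal alkyne with Al on the terminal carbon, and the derived alanate opens ethylene oxide with retention at the alkenyl carbon, which sets the 2'E olefin and gives the homoallylic alcohol directly.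

Step 10
Reactants: 19 (3E,7Z,10E)-4,8,10-trimethyl-12-phenyldodeca-3,7,10-trien-1-ol
Product: 20 (3E,7Z,10E)-4,8,10-trimethyl-12-phenyldodeca-3,7,10-trienal
Conditions: Dess–Martin periodinane (1.3 equiv), pyridine, CH2Cl2, 0 °C, 1 h; short silica plug, used at once
Reagents that add atoms: none
Why: the buffered Dess–Martin oxidation is fast and neutral, so the β,γ-unsaturated aldehyde is obtained without migration of the C3 olefin into conjugation.

Step 11
Reactants: 21 methyl 3-oxopentanoate
Product: 22 methyl 2-diazo-3-oxopentanoate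
Conditions: 4-acetamidobenzenesulfonyl azide, Et3N, MeCN, 0 °C → rt
Reagents that add atoms: 4-acetamidobenzenesulfonyl azide, CC(=O)Nc1ccc(cc1)S(=O)(=O)N=[N+]=[N-]
Why: Regitz diazo transfer to the doubly activated methylene of a β-keto ester is high-yielding and regiospecific.

Step 12
Reactants: 22 methyl 2-diazo-3-oxopentanoate
Product: 23 methyl 2-methoxy-3-oxopentanoate (racemic)
Conditions: Rh2(OAc)4 (1 mol %), MeOH (5 equiv), CH2Cl2, rt → 40 °C
Reagents that add atoms: methanol, CO
Why: O–H insertion of the rhodium carbenoid into methanol installs the methoxy group that becomes the 3-OMe of the pyrone, and Wolff rearrangement does not compete under these mild conditions.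

Step 13
Reactants: 23 methyl 2-methoxy-3-oxopentanoate; 20 (3E,7Z,10E)-4,8,10-trimethyl-12-phenyldodeca-3,7,10-trienal
Product: 25 methyl (7E,11Z,14E)-5-hydroxy-2-methoxy-4,8,12,14-tetramethyl-3-oxo-16-phenylhexadeca-7,11,14-trienoate (diastereomer mixture), via sodium lithium dienolate 24 (not isolated)
Conditions: 23 (2 equiv), NaH, THF, 0 °C; n-BuLi, 0 °C; then 20 (1 equiv), −78 °C, 30 min; AcOH quench at −78 °C
Reagents that add atoms: none
Why: in this intermolecular aldol addition of a β-keto ester dianion, the more reactive γ-carbanion adds to the aldehyde at −78 °C faster than it enolises it, forming the future pyrone C5–C6 bond; the three new stereocentres are formed unselectively and are all erased in steps 14 and 15.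

Step 14
Reactants: 25 methyl (7E,11Z,14E)-5-hydroxy-2-methoxy-4,8,12,14-tetramethyl-3-oxo-16-phenylhexadeca-7,11,14-trienoate
Product: 26 methyl (7E,11Z,14E)-2-methoxy-4,8,12,14-tetramethyl-3,5-dioxo-16-phenylhexadeca-7,11,14-trienoate
Conditions: Dess–Martin periodinane (1.5 equiv), pyridine, CH2Cl2, 0 °C → rt
Reagents that add atoms: none
Why: Dess–Martin oxidation of the β-hydroxy ketone gives the 3,5-diketo ester under neutral conditions that leave the three trisubstituted olefins in place.

Step 15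
Reactants: 26 methyl (7E,11Z,14E)-2-methoxy-4,8,12,14-tetramethyl-3,5-dioxo-16-phenylhexadeca-7,11,14-trienoate
Product: 27 lehualide A, 4-hydroxy-3-methoxy-5-methyl-6-[(2E,6Z,9E)-3,7,9-trimethyl-11-phenylundeca-2,6,9-trien-1-yl]-2H-pyran-2-one
Conditions: DBU (2 equiv), toluene, rt → 50 °C; 1 M HCl work-up
Reagents that add atoms: none
Why: base-mediated enolisation and lactonisation of the C5 enol oxygen onto the methyl ester gives the 4-hydroxy-2-pyrone, and the resulting pyronate anion shields the skipped C1' position from deprotonation until acid work-up.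

## Compound list

1 | phenylacetaldehyde | O=CCc1ccccc1 | starting material
2 | ethyl 2-(triphenylphosphoranylidene)propanoate | CCOC(=O)C(C)=P(c1ccccc1)(c1ccccc1)c1ccccc1 | starting material
3 | ethyl (2E)-2-methyl-4-phenylbut-2-enoate | CCOC(=O)/C(C)=C/Cc1ccccc1 | intermediate
4 | (2E)-2-methyl-4-phenylbut-2-en-1-ol | OC/C(C)=C/Cc1ccccc1 | intermediate
5 | [(2E)-4-bromo-3-methylbut-2-en-1-yl]benzene | BrC/C(C)=C/Cc1ccccc1 | intermediate
6 | but-2-yn-1-ol | CC#CCO | starting material
7 | sodium 2,2-bis(2-methoxyethoxy)-3-methyl-2,5-dihydro-1,2-oxaaluminol-2-uide (cyclic alkenylaluminate, not isolated) | [Na+].CC1=CCO[Al-]1(OCCOC)OCCOC | intermediate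
8 | (2Z)-3-iodobut-2-en-1-ol | C/C(I)=C/CO | intermediate
9 | (2Z)-1-bromo-3-iodobut-2-ene | C/C(I)=C/CBr | intermediate
10 | trimethyl(prop-1-yn-1-yl)silane | CC#C[Si](C)(C)C | starting material
11 | [3-(trimethylsilyl)prop-2-yn-1-yl]lithium (not isolated) | [Li]CC#C[Si](C)(C)C | intermediate
12 | [(5Z)-6-iodohept-5-en-1-yn-1-yl]trimethylsilane | C/C(I)=C/CCC#C[Si](C)(C)C | intermediate
13 | [(2E)-7-(trimethylsilyl)hept-2-en-6-yn-2-yl]lithium (Li cis to the chain CH2, not isolated) | C/C([Li])=C/CCC#C[Si](C)(C)C | intermediate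
14 | bromo[(2Z)-7-(trimethylsilyl)hept-2-en-6-yn-2-yl]zinc (Zn cis to the chain CH2, not isolated) | C/C([Zn]Br)=C/CCC#C[Si](C)(C)C | intermediate
15 | trimethyl[(5Z,8E)-6,8-dimethyl-10-phenyldeca-5,8-dien-1-yn-1-yl]silane | C[Si](C)(C)C#CCC/C=C(/C)C/C(C)=C/Cc1ccccc1 | intermediate
16 | [(2E,5Z)-3,5-dimethyldeca-2,5-dien-9-yn-1-yl]benzene | C#CCC/C=C(/C)C/C(C)=C/Cc1ccccc1 | intermediate
17 | dimethyl[(1E,5Z,8E)-2,6,8-trimethyl-10-phenyldeca-1,5,8-trien-1-yl]alumane (not isolated) | C[Al](C)/C=C(\C)CC/C=C(/C)C/C(C)=C/Cc1ccccc1 | intermediate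
18 | lithium butyl(dimethyl)[(1E,5Z,8E)-2,6,8-trimethyl-10-phenyldeca-1,5,8-trien-1-yl]aluminate (not isolated) | [Li+].CCCC[Al-](C)(C)/C=C(\C)CC/C=C(/C)C/C(C)=C/Cc1ccccc1 | intermediate
19 | (3E,7Z,10E)-4,8,10-trimethyl-12-phenyldodeca-3,7,10-trien-1-ol | OCC/C=C(\C)CC/C=C(/C)C/C(C)=C/Cc1ccccc1 | intermediate
20 | (3E,7Z,10E)-4,8,10-trimethyl-12-phenyldodeca-3,7,10-trienal | O=CC/C=C(\C)CC/C=C(/C)C/C(C)=C/Cc1ccccc1 | intermediate
21 | methyl 3-oxopentanoate | CCC(=O)CC(=O)OC | starting material
22 | methyl 2-diazo-3-oxopentanoate | CCC(=O)C(=[N+]=[N-])C(=O)OC | intermediate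
23 | methyl 2-methoxy-3-oxopentanoate (racemic) | CCC(=O)C(OC)C(=O)OC | intermediate
24 | sodium lithium 1,2-dimethoxypenta-1,3-diene-1,3-diolate (γ-dianion of 23, not isolated) | [Na+].[Li+].CC=C([O-])C(OC)=C([O-])OC | intermediate
25 | methyl (7E,11Z,14E)-5-hydroxy-2-methoxy-4,8,12,14-tetramethyl-3-oxo-16-phenylhexadeca-7,11,14-trienoate (diastereomer mixture at C2, C4, C5) | COC(=O)C(OC)C(=O)C(C)C(O)C/C=C(\C)CC/C=C(/C)C/C(C)=C/Cc1ccccc1 | intermediate
26 | methyl (7E,11Z,14E)-2-methoxy-4,8,12,14-tetramethyl-3,5-dioxo-16-phenylhexadeca-7,11,14-trienoate (keto/enol mixture) | COC(=O)C(OC)C(=O)C(C)C(=O)C/C=C(\C)CC/C=C(/C)C/C(C)=C/Cc1ccccc1 | intermediate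
27 | lehualide A, 4-hydroxy-3-methoxy-5-methyl-6-[(2E,6Z,9E)-3,7,9-trimethyl-11-phenylundeca-2,6,9-trien-1-yl]-2H-pyran-2-one | COc1c(O)c(C)c(C/C=C(\C)CC/C=C(/C)C/C(C)=C/Cc2ccccc2)oc1=O | target

## Summary

Total steps: 15.
Longest linear sequence: 10 steps (6 → 8 → 9 → 12 → 15 → 16 → 19 → 20 → 25 → 26 → 27; the branch from 1 is equally long).

**Steps most likely to fail**

Step 7 (alkenyl–allyl coupling; risk of branched or geometry-scrambled product from the π-allyl intermediate, and homocoupling). The fallback sets out from 12 and comes back at 15, and takes the 9'E olefin from a syn-carbometalation instead of an allylpalladium species. Compound 12 is lithiated as before (t-BuLi, Et2O, −78 °C, through 13) and trapped with paraformaldehyde to give (2Z)-2-methyl-7-(trimethylsilyl)hept-2-en-6-yn-1-ol F1. Appel bromination (CBr4, PPh3, 0 °C) gives [(5Z)-7-bromo-6-methylhept-5-en-1-yn-1-yl]trimethylsilane F2. SN2 coupling with HC≡CMgBr catalysed by CuBr·SMe2 in THF gives trimethyl[(5Z)-6-methylnon-5-ene-1,8-diyn-1-yl]silane F3. Zr-catalysed carboalumination of the terminal alkyne only (Me3Al, Cp2ZrCl2, CH2Cl2) gives dimethyl[(1E,4Z)-2,4-dimethyl-9-(trimethylsilyl)nona-1,4-dien-8-yn-1-yl]alumane F4, which is coupled in the same flask with benzyl bromide and Pd(PPh3)4 to give 15.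

Step 9 (the alanate may open ethylene oxide sluggishly or transfer an alkyl group instead of the alkenyl group). The fallback sets out from 16 and comes back at 19, replacing the two-carbon epoxide opening by a one-carbon trap and a one-carbon homologation. The alane 17, made from 16 as before, is trapped with paraformaldehyde to give (2E,6Z,9E)-3,7,9-trimethyl-11-phenylundeca-2,6,9-trien-1-ol F5. MnO2 in CH2Cl2 gives (2E,6Z,9E)-3,7,9-trimethyl-11-phenylundeca-2,6,9-trienal F6. Methylenation with Ph3P=CH2 in THF gives [(2E,5Z,9E)-3,5,9-trimethyldodeca-2,5,9,11-tetraen-1-yl]benzene F7. Hydroboration of the terminal vinyl group alone with Cy2BH in THF at 0 °C gives dicyclohexyl[(3E,7Z,10E)-4,8,10-trimethyl-12-phenyldodeca-3,7,10-trien-1-yl]borane F8, which NaOH/H2O2 oxidises to 19.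

Step 13 (the β,γ-unsaturated aldehyde 20 can enolise or isomerise under the basic dianion, or decompose on handling). The fallback sets out from 19 and comes back at 26, replacing the aldol and oxidation by a Claisen-type acylation with a stable, less acidic acyl donor. Alcohol 19 is oxidised with TEMPO and PhI(OAc)2 in MeCN–water to (3E,7Z,10E)-4,8,10-trimethyl-12-phenyldodeca-3,7,10-trienoic acid F9. Coupling with HN(OMe)Me·HCl (EDC·HCl, Et3N, CH2Cl2) gives (3E,7Z,10E)-N-methoxy-N,4,8,10-tetramethyl-12-phenyldodeca-3,7,10-trienamide F10. C-acylation of the dianion 24 (from 23, 2.5 equiv, THF, −78 → 0 °C) with F10 gives the diketo ester 26 directly, so 20 and 25 are bypassed.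

## Further compounds

F1 | step 7 | (2Z)-2-methyl-7-(trimethylsilyl)hept-2-en-6-yn-1-ol | OC/C(C)=C\CCC#C[Si](C)(C)C
F2 | step 7 | [(5Z)-7-bromo-6-methylhept-5-en-1-yn-1-yl]trimethylsilane | BrC/C(C)=C\CCC#C[Si](C)(C)C
F3 | step 7 | trimethyl[(5Z)-6-methylnon-5-ene-1,8-diyn-1-yl]silane | C#CC/C(C)=C\CCC#C[Si](C)(C)C
F4 | step 7 | dimethyl[(1E,4Z)-2,4-dimethyl-9-(trimethylsilyl)nona-1,4-dien-8-yn-1-yl]alumane | C[Al](C)/C=C(\C)C/C(C)=C\CCC#C[Si](C)(C)C
F5 | step 9 | (2E,6Z,9E)-3,7,9-trimethyl-11-phenylundeca-2,6,9-trien-1-ol | OC/C=C(\C)CC/C=C(/C)C/C(C)=C/Cc1ccccc1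
F6 | step 9 | (2E,6Z,9E)-3,7,9-trimethyl-11-phenylundeca-2,6,9-trienal | O=C/C=C(\C)CC/C=C(/C)C/C(C)=C/Cc1ccccc1
F7 | step 9 | [(2E,5Z,9E)-3,5,9-trimethyldodeca-2,5,9,11-tetraen-1-yl]benzene | C=C/C=C(\C)CC/C=C(/C)C/C(C)=C/Cc1ccccc1
F8 | step 9 | dicyclohexyl[(3E,7Z,10E)-4,8,10-trimethyl-12-phenyldodeca-3,7,10-trien-1-yl]borane | C(C/C=C(\C)CC/C=C(/C)C/C(C)=C/Cc1ccccc1)B(C1CCCCC1)C1CCCCC1
F9 | step 13 | (3E,7Z,10E)-4,8,10-trimethyl-12-phenyldodeca-3,7,10-trienoic acid | OC(=O)C/C=C(\C)CC/C=C(/C)C/C(C)=C/Cc1ccccc1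
F10 | step 13 | (3E,7Z,10E)-N-methoxy-N,4,8,10-tetramethyl-12-phenyldodeca-3,7,10-trienamide | CON(C)C(=O)C/C=C(\C)CC/C=C(/C)C/C(C)=C/Cc1ccccc1
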